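The two-carbon bridge between ring D (the ortho-phenylene) and ring A (the 5-aryloxy-3,4-dioxygenated ring) has two benzylic carbons, so it is traced back to a D–CH2–O–CH2–A dibenzyl ether. An 18-membered tetramethyl-protected macrocyclic ether, closed by a Williamson reaction, is treated with n-BuLi. The [1,2]-Wittig rearrangement then makes the benzylic C–C bond, pushes the oxygen out of the ring and contracts it to the 17-membered skeleton in one operation. The open chain is assembled by two SNAr diaryl ether formations and a Wittig–hydrogenation. Ring A is carried as a methyl ester and ring D is added last as an aldehyde, so the two benzylic termini differ without extra protecting groups.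

Key step: step 12

Ring labels: A = 5-aryloxy-3,4-dioxygenated ring, B = para-phenylene, C = 2-aryloxy-3,4-dioxygenated ring, D = ortho-phenylene.

Assumption: methyl 3-hydroxy-4,5-dimethoxybenzoate is taken as a purchasable compound, and the alkene of step 5 is carried as an E/Z mixture because step 6 saturates it.

Step 1
Reactants: 1 methyl 3-hydroxy-4,5-dimethoxybenzoate; 2 4-fluorobenzaldehyde
Product: 3 methyl 3-(4-formylphenoxy)-4,5-dimethoxybenzoate
Conditions: K2CO3, DMF, 120 °C
Reagents that add atoms: none
Why: Nucleophilic aromatic substitution (SNAr) in which the para-formyl group activates the C–F bond toward the phenoxide of 1, while the ring A ester is inert and keeps the two future benzylic carbons at different oxidation levels.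

Step 2
Reactants: 3 methyl 3-(4-formylphenoxy)-4,5-dimethoxybenzoate
Product: 4 methyl 3-[4-(hydroxymethyl)phenoxy]-4,5-dimethoxybenzoate
Conditions: NaBH4, MeOH/THF, 0 °C
Reagents that add atoms: none
Why: Chemoselective borohydride reduction, since NaBH4 at 0 °C reduces the aldehyde and leaves the aromatic methyl ester untouched.

Step 3
Reactants: 4 methyl 3-[4-(hydroxymethyl)phenoxy]-4,5-dimethoxybenzoate
Product: 5 {4-[2,3-dimethoxy-5-(methoxycarbonyl)phenoxy]benzyl}triphenylphosphonium bromide
Conditions: PPh3·HBr, MeCN, reflux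
Reagents that add atoms: triphenylphosphine hydrobromide, [Br-].c1ccc(cc1)[PH+](c1ccccc1)c1ccccc1
Why: Direct phosphonium salt formation from a benzylic alcohol, in which HBr ionises the para-aryloxy-stabilised alcohol and triphenylphosphine captures it, so no benzylic bromide has to be isolated and the ester is not affected.

Step 4
Reactants: 6 2-hydroxy-3,4-dimethoxybenzaldehyde
Product: 7 2-(benzyloxy)-3,4-dimethoxybenzaldehyde
Conditions: BnBr, K2CO3, DMF, 50 °C
Reagents that add atoms: benzyl bromide, BrCc1ccccc1
Why: Williamson O-benzylation of the phenol, which masks the ring C hydroxyl during the olefination with a group that step 6 removes at no extra cost.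

Step 5
Reactants: 5 {4-[2,3-dimethoxy-5-(methoxycarbonyl)phenoxy]benzyl}triphenylphosphonium bromide; 7 2-(benzyloxy)-3,4-dimethoxybenzaldehyde
Product: 9 methyl 3-{4-[2-(2-benzyloxy-3,4-dimethoxyphenyl)ethenyl]phenoxy}-4,5-dimethoxybenzoate (E/Z mixture), via phosphonium ylide 8 (not isolated)
Conditions: K2CO3, 18-crown-6 (cat.), CH2Cl2, reflux
Reagents that add atoms: none
Why: Wittig olefination under mild solid–liquid carbonate conditions, which generate the semi-stabilised benzylic ylide 8 without attacking the methyl ester and should join rings B and C through the future ethylene bridge.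

Step 6
Reactants: 9 methyl 3-{4-[2-(2-benzyloxy-3,4-dimethoxyphenyl)ethenyl]phenoxy}-4,5-dimethoxybenzoate
Product: 10 methyl 3-{4-[2-(2-hydroxy-3,4-dimethoxyphenyl)ethyl]phenoxy}-4,5-dimethoxybenzoate
Conditions: H2 (1 atm), Pd/C (10% palladium on carbon), EtOAc/MeOH, rt
Reagents that add atoms: none
Why: Catalytic hydrogenation saturates the stilbene and hydrogenolyses the benzyl ether in the same operation, while diaryl ether, methyl ethers and ester are stable to these conditions.

Step 7
Reactants: 10 methyl 3-{4-[2-(2-hydroxy-3,4-dimethoxyphenyl)ethyl]phenoxy}-4,5-dimethoxybenzoate; 11 2-fluorobenzaldehyde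
Product: 12 methyl 3-(4-{2-[2-(2-formylphenoxy)-3,4-dimethoxyphenyl]ethyl}phenoxy)-4,5-dimethoxybenzoate
Conditions: Cs2CO3, DMF, 120 °C
Reagents that add atoms: none
Why: SNAr in which the ortho-formyl group activates fluoride displacement by the electron-rich ring C phenoxide, and the new ring D aldehyde is the only aldehyde in the molecule because ring A still carries an ester.

Step 8
Reactants: 12 methyl 3-(4-{2-[2-(2-formylphenoxy)-3,4-dimethoxyphenyl]ethyl}phenoxy)-4,5-dimethoxybenzoate
Product: 13 methyl 3-[4-(2-{2-[2-(hydroxymethyl)phenoxy]-3,4-dimethoxyphenyl}ethyl)phenoxy]-4,5-dimethoxybenzoate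
Conditions: NaBH4, MeOH/THF, 0 °C
Reagents that add atoms: none
Why: Chemoselective borohydride reduction of the aldehyde in the presence of the methyl ester, as in step 2.

Step 9
Reactants: 13 methyl 3-[4-(2-{2-[2-(hydroxymethyl)phenoxy]-3,4-dimethoxyphenyl}ethyl)phenoxy]-4,5-dimethoxybenzoate
Product: 14 methyl 3-[4-(2-{2-[2-(bromomethyl)phenoxy]-3,4-dimethoxyphenyl}ethyl)phenoxy]-4,5-dimethoxybenzoate
Conditions: PBr3, CH2Cl2, 0 °C
Reagents that add atoms: phosphorus tribromide, BrP(Br)Br
Why: Conversion of a primary benzylic alcohol into the bromide by bromide displacement on the phosphite ester, giving a 2-aryloxybenzyl bromide that is robust enough to carry forward and leaving ester and ethers untouched at 0 °C.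

Step 10
Reactants: 14 methyl 3-[4-(2-{2-[2-(bromomethyl)phenoxy]-3,4-dimethoxyphenyl}ethyl)phenoxy]-4,5-dimethoxybenzoate
Product: 15 {3-[4-(2-{2-[2-(bromomethyl)phenoxy]-3,4-dimethoxyphenyl}ethyl)phenoxy]-4,5-dimethoxyphenyl}methanol
Conditions: i-Bu2AlH, CH2Cl2, −78 °C; aq. potassium sodium tartrate
Reagents that add atoms: none
Why: Aluminium hydride reduction of the aryl ester to the benzylic alcohol at low temperature, a known chemoselective reduction under which a benzylic bromide is not displaced by hydride.

Step 11
Reactants: 15 {3-[4-(2-{2-[2-(bromomethyl)phenoxy]-3,4-dimethoxyphenyl}ethyl)phenoxy]-4,5-dimethoxyphenyl}methanol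
Product: 16 18-membered macrocyclic dibenzyl ether (rings D and A linked by CH2–O–CH2; four methyl ethers)
Conditions: NaH, n-Bu4NI (cat.), THF, 50 °C, slow addition of 15 (about 2 mM)
Reagents that add atoms: none
Why: Intramolecular Williamson ether synthesis in which the ring A benzylic alkoxide displaces the reactive ring D benzylic bromide, with slow addition at high dilution to favour closure of the 18-membered ring over oligomerisation.

Step 12
Reactants: 16 18-membered macrocyclic dibenzyl ether
Product: 19 racemic 17-membered macrocyclic carbinol with a D–CH(OH)–CH2–A bridge (four methyl ethers), via alpha-lithio ether 17 (not isolated), via lithium alkoxide 18 (not isolated)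
Conditions: n-BuLi, THF, −78 → 0 °C; aq. NH4Cl
Reagents that add atoms: none
Why: n-BuLi removes a proton from the doubly activated (aryl plus alpha-oxygen) benzylic CH2 next to ring D to give 17, whose other C–O bond breaks homolytically to a ring A benzyl radical and a lithium ketyl, and these recombine at carbon to give alkoxide 18, which is a [1,2]-Wittig rearrangement. The closest known reaction is the [1,2]-Wittig rearrangement of dibenzyl ether to 1,2-diphenylethanol, together with its ring-contracting version on cyclic dibenzyl ethers, applied here to an 18-membered ring. The 17-membered carbocycle is closed by recombination of the radical pair, which the rest of the macrocycle holds together; this amounts to a 1,2-shift of the ring A benzyl group from oxygen to carbon and leaves the oxygen exocyclic as the hydroxyl. The new carbinol stereocentre is formed without control and is racemic, which is acceptable because step 13 removes it. The selectivity needed is benzylic deprotonation over ortho-lithiation of the methoxy- and aryloxy-substituted rings; it should be secured by the higher kinetic acidity of the alpha-oxy benzylic C–H bonds at low temperature, by the inductive and coordinating ortho-aryloxy group on ring D, and by the absence of beta-hydrogens that could divert the anion into elimination. Which of the two benzylic sites is deprotonated does not matter for the final bridge, since the hydroxyl is deleted in the next step.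

Step 13
Reactants: 19 racemic 17-membered macrocyclic carbinol
Product: 20 tetra-O-methyl ether of the target (17-membered macrocycle with D–CH2–CH2–A bridge)
Conditions: Et3SiH, CF3CO2H, CH2Cl2, 0 °C → rt
Reagents that add atoms: none
Why: Ionic hydrogenation in which the acid ionises the secondary benzylic alcohol to a cation stabilised by the ortho-aryloxy ring D and the silane delivers hydride, which deletes the only stereocentre.

Step 14
Reactants: 20 tetra-O-methyl ether of the target
Product: 21 target bis(bibenzyl) tetraphenol (CNP0114693.0)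
Conditions: BBr3, CH2Cl2, −78 °C → rt; then MeOH/H2O
Reagents that add atoms: none
Why: Lewis-acid demethylation of aryl methyl ethers, in which bromide attacks the methyl group of each boron-complexed ether, should free both catechols while the diaryl ether bonds, which lack an alkyl carbon for displacement, stay intact.

Compound list
1 | methyl 3-hydroxy-4,5-dimethoxybenzoate | COC(=O)c1cc(O)c(OC)c(OC)c1 | starting material
2 | 4-fluorobenzaldehyde | O=Cc1ccc(F)cc1 | starting material
3 | methyl 3-(4-formylphenoxy)-4,5-dimethoxybenzoate | COC(=O)c1cc(Oc2ccc(C=O)cc2)c(OC)c(OC)c1 | intermediate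
4 | methyl 3-[4-(hydroxymethyl)phenoxy]-4,5-dimethoxybenzoate | COC(=O)c1cc(Oc2ccc(CO)cc2)c(OC)c(OC)c1 | intermediate
5 | {4-[2,3-dimethoxy-5-(methoxycarbonyl)phenoxy]benzyl}triphenylphosphonium bromide | COC(=O)c1cc(Oc2ccc(C[P+](c3ccccc3)(c3ccccc3)c3ccccc3)cc2)c(OC)c(OC)c1.[Br-] | intermediate
6 | 2-hydroxy-3,4-dimethoxybenzaldehyde | COc1ccc(C=O)c(O)c1OC | starting material
7 | 2-(benzyloxy)-3,4-dimethoxybenzaldehyde | COc1ccc(C=O)c(OCc2ccccc2)c1OC | intermediate
8 | {4-[2,3-dimethoxy-5-(methoxycarbonyl)phenoxy]benzylidene}triphenylphosphorane (ylide, not isolated) | COC(=O)c1cc(Oc2ccc(C=P(c3ccccc3)(c3ccccc3)c3ccccc3)cc2)c(OC)c(OC)c1 | intermediate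
9 | methyl 3-{4-[2-(2-benzyloxy-3,4-dimethoxyphenyl)ethenyl]phenoxy}-4,5-dimethoxybenzoate (E/Z mixture) | COC(=O)c1cc(Oc2ccc(C=Cc3ccc(OC)c(OC)c3OCc3ccccc3)cc2)c(OC)c(OC)c1 | intermediate
10 | methyl 3-{4-[2-(2-hydroxy-3,4-dimethoxyphenyl)ethyl]phenoxy}-4,5-dimethoxybenzoate | COC(=O)c1cc(Oc2ccc(CCc3ccc(OC)c(OC)c3O)cc2)c(OC)c(OC)c1 | intermediate
11 | 2-fluorobenzaldehyde | O=Cc1ccccc1F | starting material
12 | methyl 3-(4-{2-[2-(2-formylphenoxy)-3,4-dimethoxyphenyl]ethyl}phenoxy)-4,5-dimethoxybenzoate | COC(=O)c1cc(Oc2ccc(CCc3ccc(OC)c(OC)c3Oc3ccccc3C=O)cc2)c(OC)c(OC)c1 | intermediate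
13 | methyl 3-[4-(2-{2-[2-(hydroxymethyl)phenoxy]-3,4-dimethoxyphenyl}ethyl)phenoxy]-4,5-dimethoxybenzoate | COC(=O)c1cc(Oc2ccc(CCc3ccc(OC)c(OC)c3Oc3ccccc3CO)cc2)c(OC)c(OC)c1 | intermediate
14 | methyl 3-[4-(2-{2-[2-(bromomethyl)phenoxy]-3,4-dimethoxyphenyl}ethyl)phenoxy]-4,5-dimethoxybenzoate | COC(=O)c1cc(Oc2ccc(CCc3ccc(OC)c(OC)c3Oc3ccccc3CBr)cc2)c(OC)c(OC)c1 | intermediate
15 | {3-[4-(2-{2-[2-(bromomethyl)phenoxy]-3,4-dimethoxyphenyl}ethyl)phenoxy]-4,5-dimethoxyphenyl}methanol | OCc1cc(Oc2ccc(CCc3ccc(OC)c(OC)c3Oc3ccccc3CBr)cc2)c(OC)c(OC)c1 | intermediate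
16 | 18-membered macrocyclic dibenzyl ether, D–CH2–O–CH2–A, tetramethyl ether | COc1cc2cc(c1OC)Oc1ccc(cc1)CCc1ccc(OC)c(OC)c1Oc1ccccc1COC2 | intermediate
17 | alpha-lithio ether of 16, lithiated at the benzylic carbon next to ring D (not isolated) | COc1cc2cc(c1OC)Oc1ccc(cc1)CCc1ccc(OC)c(OC)c1Oc1ccccc1C([Li])OC2 | intermediate
18 | lithium alkoxide of the ring-contracted carbinol (not isolated) | COc1cc2cc(c1OC)Oc1ccc(cc1)CCc1ccc(OC)c(OC)c1Oc1ccccc1C(O[Li])C2 | intermediate
19 | racemic 17-membered macrocyclic carbinol, D–CH(OH)–CH2–A, tetramethyl ether | COc1cc2cc(c1OC)Oc1ccc(cc1)CCc1ccc(OC)c(OC)c1Oc1ccccc1C(O)C2 | intermediate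
20 | tetra-O-methyl ether of the target, D–CH2–CH2–A | COc1cc2cc(c1OC)Oc1ccc(cc1)CCc1ccc(OC)c(OC)c1Oc1ccccc1CC2 | intermediate
21 | CNP0114693.0, macrocyclic bis(bibenzyl) with catechols on rings A and C (no stereocentre) | Oc1cc2cc(c1O)Oc1ccc(cc1)CCc1ccc(O)c(O)c1Oc1ccccc1CC2 | target

Total step count: 14. Longest linear sequence: 13 steps (steps 1–3 and 5–14); step 4 is a one-step side branch.

Steps most likely to fail

Step 12. Ring lithiation ortho to the methoxy or aryloxy groups may compete with benzylic deprotonation, or the radical pair may fail to recombine cleanly, so that unrearranged or ring-opened material results. The fallback leaves the rearrangement and closes the same bridge by olefination, setting out from 15. The benzylic alcohol would be oxidised with MnO2 (CH2Cl2, rt) to 3-[4-(2-{2-[2-(bromomethyl)phenoxy]-3,4-dimethoxyphenyl}ethyl)phenoxy]-4,5-dimethoxybenzaldehyde F1. The bromide would be quaternised with PPh3 (toluene, 90 °C) to the formyl-substituted benzylic triphenylphosphonium bromide F2. Intramolecular Wittig olefination (NaOMe, CH2Cl2/MeOH, high dilution) would close the ring to the 17-membered macrocyclic stilbene F3, as an E/Z mixture. Hydrogenation (H2, Pd/C, EtOAc) would then give 20, where the route is rejoined.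

Step 11. Intermolecular alkylation may outpace closure of the 18-membered ring and give dimers and oligomers. The fallback replaces alkoxide displacement by a reductive etherification, setting out from 15. Silylation (Et3SiOSO2CF3, 2,6-lutidine, CH2Cl2, −78 °C) would give the triethylsilyl ether F4. Oxidation of the benzylic bromide with N-methylmorpholine N-oxide (MeCN, rt) would give the silyloxy aldehyde F5. Treatment with catalytic BiBr3 and Et3SiH in MeCN at high dilution would join the aldehyde carbon to the silyl ether oxygen and reduce the oxocarbenium ion, returning to the route at 16.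

Step 13. The benzylic cation may be captured across the ring by one of the electron-rich arenes (Friedel–Crafts alkylation), or the reduction may stall after loss of a proton. The fallback avoids a free cation, setting out from 19. Acetylation (Ac2O, pyridine, 4-(dimethylamino)pyridine, CH2Cl2) would give the benzylic acetate F6. Hydrogenolysis of its benzylic C–O bond (H2, Pd/C, EtOAc/AcOH) would return to the route at 20.

Further compounds
F1 | step 12 | 3-[4-(2-{2-[2-(bromomethyl)phenoxy]-3,4-dimethoxyphenyl}ethyl)phenoxy]-4,5-dimethoxybenzaldehyde | O=Cc1cc(Oc2ccc(CCc3ccc(OC)c(OC)c3Oc3ccccc3CBr)cc2)c(OC)c(OC)c1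
F2 | step 12 | {2-[6-(2-{4-[5-formyl-2,3-dimethoxyphenoxy]phenyl}ethyl)-2,3-dimethoxyphenoxy]benzyl}triphenylphosphonium bromide | O=Cc1cc(Oc2ccc(CCc3ccc(OC)c(OC)c3Oc3ccccc3C[P+](c3ccccc3)(c3ccccc3)c3ccccc3)cc2)c(OC)c(OC)c1.[Br-]
F3 | step 12 | 17-membered macrocyclic stilbene, D–CH=CH–A, tetramethyl ether (E/Z mixture) | COc1cc2cc(c1OC)Oc1ccc(cc1)CCc1ccc(OC)c(OC)c1Oc1ccccc1C=C2
F4 | step 11 | triethylsilyl ether of 15 | CC[Si](CC)(CC)OCc1cc(Oc2ccc(CCc3ccc(OC)c(OC)c3Oc3ccccc3CBr)cc2)c(OC)c(OC)c1
F5 | step 11 | 2-{6-[2-(4-{2,3-dimethoxy-5-[(triethylsilyloxy)methyl]phenoxy}phenyl)ethyl]-2,3-dimethoxyphenoxy}benzaldehyde | CC[Si](CC)(CC)OCc1cc(Oc2ccc(CCc3ccc(OC)c(OC)c3Oc3ccccc3C=O)cc2)c(OC)c(OC)c1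
F6 | step 13 | acetate of carbinol 19 (racemic) | COc1cc2cc(c1OC)Oc1ccc(cc1)CCc1ccc(OC)c(OC)c1Oc1ccccc1C(OC(C)=O)C2
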